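**Plan**

- Retrosynthesis: gardenin D (24) is masked as its 5-O-methyl 3'-O-benzyl ether 22. The O1–C2 bond of ring C is cut to give ortho-hydroxyaryl ynone 20. In 20 the O1–C8a and C4–C4a bonds are cut together, leaving 3,4,5,6-tetramethoxybenzyne (from silyl triflate 9) and arylpropiolic acid 14.
- Enabling feature: in ring A, C8a (bearing O1) and C4a (bearing the C4 carbonyl) are adjacent, and the other neighbour of each (C8 and C5) carries a methoxy-type oxygen. They are therefore the two equivalent termini of a symmetric tetramethoxybenzyne, which can insert into the carboxyl C–O bond with no regiochemical question.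
- Forward: ring A is carried complete from 1,2,3,4-tetramethoxybenzene into 9 (four steps) and ring B from O-benzylisovanillin into 14 (two steps). The insertion joins them as open-chain 20, ring C then closes 6-endo (O1–C2) through a diethylamine adduct, and BCl3 frees the 5- and 3'-hydroxyls.
- Stereochemistry: the target has no stereocentre and no stereogenic double bond, so nothing has to be set.

Key step: step 7

Assumption: 1,2,3,4-tetramethoxybenzene (1) and 3-benzyloxy-4-methoxybenzaldehyde (10, O-benzylisovanillin) are taken as catalogue compounds; 10 is otherwise one step from isovanillin (BnBr, K2CO3, DMF).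

**Route**

Step 1
Reactants: 1 1,2,3,4-tetramethoxybenzene
Product: 4 2,3,4,5-tetramethoxyphenol, via aryllithium 2 (not isolated), via lithium aryltrimethoxyborate 3 (not isolated)
Conditions: n-BuLi, TMEDA, THF, 0 °C; B(OMe)3, −78 °C to rt; AcOH, 30% H2O2, 0 °C to rt
Reagents that add atoms: hydrogen peroxide, OO
Why: Directed ortho-lithiation beside a methoxy group (the two ring C–H positions of 1 are equivalent), borylation and oxidative C–B to C–O conversion form a standard arene hydroxylation sequence.

Step 2
Reactants: 4 2,3,4,5-tetramethoxyphenol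
Product: 5 2-bromo-3,4,5,6-tetramethoxyphenol
Conditions: NBS (1.0 equiv), MeCN, −20 to 0 °C, dark
Reagents that add atoms: N-bromosuccinimide, O=C1CCC(=O)N1Br
Why: Electrophilic aromatic bromination of a phenol whose single free ring position lies ortho to the hydroxyl, so substitution can only give 5.

Step 3
Reactants: 5 2-bromo-3,4,5,6-tetramethoxyphenol
Product: 6 (2-bromo-3,4,5,6-tetramethoxyphenoxy)trimethylsilane
Conditions: HMDS, THF, 65 °C; evaporate
Reagents that add atoms: hexamethyldisilazane, C[Si](C)(C)N[Si](C)(C)C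
Why: O-silylation of a phenol with HMDS releases only ammonia, so the crude silyl ether should be usable directly after evaporation.

Step 4
Reactants: 6 (2-bromo-3,4,5,6-tetramethoxyphenoxy)trimethylsilane
Product: 9 2,3,4,5-tetramethoxy-6-(trimethylsilyl)phenyl trifluoromethanesulfonate, via aryllithium 7 (not isolated), via lithium ortho-silylphenoxide 8 (not isolated)
Conditions: n-BuLi, THF, −78 °C; Tf2O, −78 to 0 °C
Reagents that add atoms: trifluoromethanesulfonic anhydride, O=S(=O)(OS(=O)(=O)C(F)(F)F)C(F)(F)F
Why: Bromine–lithium exchange triggers a retro-Brook 1,3-shift of silicon from oxygen to carbon, and the resulting phenoxide is O-triflated, the standard entry to ortho-silylaryl triflate aryne precursors.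

Step 5
Reactants: 10 3-benzyloxy-4-methoxybenzaldehyde
Product: 11 2-benzyloxy-4-(2,2-dibromovinyl)-1-methoxybenzene
Conditions: CBr4, PPh3, CH2Cl2, 0 °C
Reagents that add atoms: carbon tetrabromide, BrC(Br)(Br)Br
Why: First stage of the Corey–Fuchs reaction, a Wittig-type dibromomethylenation of an aromatic aldehyde.

Step 6
Reactants: 11 2-benzyloxy-4-(2,2-dibromovinyl)-1-methoxybenzene
Product: 14 3-(3-benzyloxy-4-methoxyphenyl)propiolic acid, via lithium acetylide 12 (not isolated), via lithium propiolate 13 (not isolated)
Conditions: n-BuLi (2.2 equiv), THF, −78 to 0 °C; CO2, −78 °C to rt; aq. HCl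
Reagents that add atoms: carbon dioxide, O=C=O
Why: Second stage of the Corey–Fuchs reaction (bromine–lithium exchange, 1,2-shift and deprotonation to the acetylide) followed by carboxylation with CO2; the acid should be purifiable by acid–base extraction.

Step 7
Reactants: 9 2,3,4,5-tetramethoxy-6-(trimethylsilyl)phenyl trifluoromethanesulfonate; 14 3-(3-benzyloxy-4-methoxyphenyl)propiolic acid
Product: 20 1-(2-hydroxy-3,4,5,6-tetramethoxyphenyl)-3-(3-benzyloxy-4-methoxyphenyl)prop-2-yn-1-one, via potassium propiolate 15 (not isolated), via tetramethoxybenzyne 16 (not isolated), via aryl anion 17 (not isolated), via benzoxetene alkoxide 18 (not isolated), via potassium phenoxide 19 (not isolated)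
Conditions: 14 (1.5 equiv), KH (1.0 equiv per 14), THF, 0 °C; then 9, KF, 18-crown-6, THF, 0 °C to rt; AcOH, −20 °C
Reagents that add atoms: none
Why: Fluoride attacks silicon of 9 and triflate leaves to release the symmetric aryne 16; the carboxylate oxygen of 15 adds to one aryne carbon, aryl anion 17 attacks the neighbouring ester carbonyl to give the four-membered alkoxide 18, and C–O cleavage of that ring delivers ortho-acyl phenoxide 19, so that O1–C8a and C4–C4a of the flavone are made in one operation. This is the known aryne insertion into the C–O bond of carboxylic acids, which turns ortho-silylaryl triflates and acids, arylpropiolic acids included, into ortho-hydroxyaryl ketones. No ring is closed (the four-membered ring is transient and reopens) and no stereocentre is formed. Regioselectivity needs no control because both aryne carbons are equivalent, each lying next to a methoxy-bearing carbon. Acyl transfer must outrun protonation of 17 to the aryl ester, which the preformed potassium salt in aprotic THF (no O–H or N–H donor) should secure, and the Z conformation of the aryl ester holds the alkyne away from the carbanion so that attack goes to C=O and not to the triple bond. Working at room temperature with a cold AcOH quench, in place of the heating usually applied, should keep phenoxide 19 from adding to its own alkyne, so that the open ynone is isolated.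

Step 8
Reactants: 20 1-(2-hydroxy-3,4,5,6-tetramethoxyphenyl)-3-(3-benzyloxy-4-methoxyphenyl)prop-2-yn-1-one
Product: 22 2-(3-benzyloxy-4-methoxyphenyl)-5,6,7,8-tetramethoxy-4H-chromen-4-one, via enaminone 21 (not isolated)
Conditions: Et2NH, EtOH, 70 °C
Reagents that add atoms: none
Why: Amine-mediated flavone synthesis from an ortho-hydroxyaryl ynone: conjugate addition of Et2NH gives the enaminone, whose phenol adds 6-endo-trig to the amine-bearing carbon with loss of Et2NH, which bypasses the 5-exo route to the aurone.

Step 9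
Reactants: 22 2-(3-benzyloxy-4-methoxyphenyl)-5,6,7,8-tetramethoxy-4H-chromen-4-one
Product: 24 gardenin D, via bis(dichloroboryl) ether 23 (not isolated)
Conditions: BCl3, pentamethylbenzene, CH2Cl2, −78 to 0 °C; H2O
Reagents that add atoms: none
Why: BCl3 ether cleavage: the benzyl ether falls at low temperature with pentamethylbenzene as cation scavenger, and the 5-methoxy group, activated by boron chelation to the C4 carbonyl, should be the only methyl ether cleaved at 0 °C.

**Compound list**

1 | 1,2,3,4-tetramethoxybenzene | COc1ccc(OC)c(OC)c1OC | starting material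
2 | (2,3,4,5-tetramethoxyphenyl)lithium | [Li]c1cc(OC)c(OC)c(OC)c1OC | intermediate (not isolated)
3 | lithium trimethoxy(2,3,4,5-tetramethoxyphenyl)borate | [Li+].CO[B-](OC)(OC)c1cc(OC)c(OC)c(OC)c1OC | intermediate (not isolated)
4 | 2,3,4,5-tetramethoxyphenol | COc1cc(O)c(OC)c(OC)c1OC | intermediate
5 | 2-bromo-3,4,5,6-tetramethoxyphenol | COc1c(Br)c(O)c(OC)c(OC)c1OC | intermediate
6 | (2-bromo-3,4,5,6-tetramethoxyphenoxy)trimethylsilane | COc1c(Br)c(O[Si](C)(C)C)c(OC)c(OC)c1OC | intermediate
7 | [2,3,4,5-tetramethoxy-6-(trimethylsilyloxy)phenyl]lithium | COc1c([Li])c(O[Si](C)(C)C)c(OC)c(OC)c1OC | intermediate (not isolated)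
8 | lithium 2,3,4,5-tetramethoxy-6-(trimethylsilyl)phenoxide | [Li+].COc1c([Si](C)(C)C)c([O-])c(OC)c(OC)c1OC | intermediate (not isolated)
9 | 2,3,4,5-tetramethoxy-6-(trimethylsilyl)phenyl trifluoromethanesulfonate | COc1c(OC)c(OC)c(OS(=O)(=O)C(F)(F)F)c([Si](C)(C)C)c1OC | intermediate
10 | 3-benzyloxy-4-methoxybenzaldehyde | COc1ccc(C=O)cc1OCc1ccccc1 | starting material
11 | 2-benzyloxy-4-(2,2-dibromovinyl)-1-methoxybenzene | COc1ccc(C=C(Br)Br)cc1OCc1ccccc1 | intermediate
12 | [(3-benzyloxy-4-methoxyphenyl)ethynyl]lithium | [Li]C#Cc1ccc(OC)c(OCc2ccccc2)c1 | intermediate (not isolated)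
13 | lithium 3-(3-benzyloxy-4-methoxyphenyl)propiolate | [Li+].[O-]C(=O)C#Cc1ccc(OC)c(OCc2ccccc2)c1 | intermediate (not isolated)
14 | 3-(3-benzyloxy-4-methoxyphenyl)propiolic acid | OC(=O)C#Cc1ccc(OC)c(OCc2ccccc2)c1 | intermediate
15 | potassium 3-(3-benzyloxy-4-methoxyphenyl)propiolate | [K+].[O-]C(=O)C#Cc1ccc(OC)c(OCc2ccccc2)c1 | intermediate (not isolated)
16 | 3,4,5,6-tetramethoxybenzyne (1,2-didehydro-3,4,5,6-tetramethoxybenzene) | COC1=C(OC)C(OC)=C(OC)C#C1 | intermediate (not isolated)
17 | potassium 2-[3-(3-benzyloxy-4-methoxyphenyl)propioloyloxy]-3,4,5,6-tetramethoxybenzenide (aryl anion) | [K+].COc1ccc(C#CC(=O)Oc2[c-]c(OC)c(OC)c(OC)c2OC)cc1OCc1ccccc1 | intermediate (not isolated)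
18 | potassium 2-[(3-benzyloxy-4-methoxyphenyl)ethynyl]-3,4,5,6-tetramethoxy-2H-1-benzoxet-2-olate (racemic, transient) | [K+].COc1ccc(C#CC2([O-])Oc3c(OC)c(OC)c(OC)c(OC)c32)cc1OCc1ccccc1 | intermediate (not isolated)
19 | potassium 2-[3-(3-benzyloxy-4-methoxyphenyl)propioloyl]-3,4,5,6-tetramethoxyphenoxide | [K+].COc1ccc(C#CC(=O)c2c([O-])c(OC)c(OC)c(OC)c2OC)cc1OCc1ccccc1 | intermediate (not isolated)
20 | 1-(2-hydroxy-3,4,5,6-tetramethoxyphenyl)-3-(3-benzyloxy-4-methoxyphenyl)prop-2-yn-1-one | COc1ccc(C#CC(=O)c2c(O)c(OC)c(OC)c(OC)c2OC)cc1OCc1ccccc1 | intermediate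
21 | (E)-3-(3-benzyloxy-4-methoxyphenyl)-3-(diethylamino)-1-(2-hydroxy-3,4,5,6-tetramethoxyphenyl)prop-2-en-1-one (drawn E; the push–pull double bond isomerises freely) | CCN(CC)/C(=C/C(=O)c1c(O)c(OC)c(OC)c(OC)c1OC)c1ccc(OC)c(OCc2ccccc2)c1 | intermediate (not isolated)
22 | 2-(3-benzyloxy-4-methoxyphenyl)-5,6,7,8-tetramethoxy-4H-chromen-4-one (3'-benzyloxy-5,6,7,8,4'-pentamethoxyflavone) | COc1ccc(-c2cc(=O)c3c(OC)c(OC)c(OC)c(OC)c3o2)cc1OCc1ccccc1 | intermediate
23 | 5,3'-bis(dichloroboryloxy)-6,7,8,4'-tetramethoxyflavone | COc1ccc(-c2cc(=O)c3c(OB(Cl)Cl)c(OC)c(OC)c(OC)c3o2)cc1OB(Cl)Cl | intermediate (not isolated)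
24 | gardenin D (5,3'-dihydroxy-6,7,8,4'-tetramethoxyflavone) | COc1ccc(-c2cc(=O)c3c(O)c(OC)c(OC)c(OC)c3o2)cc1O | target

**Step count**

Total steps: 9. Longest linear sequence: 7 (steps 1, 2, 3, 4, 7, 8, 9); the ring B branch contributes steps 5 and 6.

**Steps most likely to fail**

Step 7. The aryl anion 17 may be protonated before it reaches the ester carbonyl, which would leave the aryl ester. Phenoxide 19 may be arylated by a second aryne, or may close onto its own alkyne before the quench. The fallback abandons the aryne and uses the classical chalcone route; it sets out from 4 and 10 and returns at 22. Phenol 4 is C-acetylated at its only free ring position with AcOH and BF3·OEt2 at 90 °C to give 2'-hydroxy-3',4',5',6'-tetramethoxyacetophenone F1. Claisen–Schmidt condensation of this ketone with aldehyde 10 (KOH, EtOH, rt) gives (E)-3-(3-benzyloxy-4-methoxyphenyl)-1-(2-hydroxy-3,4,5,6-tetramethoxyphenyl)prop-2-en-1-one F2. Catalytic I2 in DMSO at 120 °C then cyclises and dehydrogenates the chalcone to flavone 22.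

Step 2. NBS may oxidise the very electron-rich free phenol, with loss of a methyl group toward a quinone, in competition with ring substitution. The fallback masks the phenol before halogenation; it sets out from 4 and returns at 5. Acetylation (Ac2O, pyridine, rt) gives 2,3,4,5-tetramethoxyphenyl acetate F3, whose remaining ring position is still activated by an ortho and a para methoxy group. NBS in MeCN at rt should then give 2-bromo-3,4,5,6-tetramethoxyphenyl acetate F4, and K2CO3 in MeOH releases bromophenol 5.

Step 9. Further methyl ethers may be lost (6-OMe beside the boron chelate, 4'-OMe beside the freed 3'-oxygen), or the benzyl cation may alkylate an electron-rich ring. The fallback separates the two deprotections; it sets out from 22 and returns at 24. Hydrogenolysis (H2, 10% Pd/C, EtOAc/MeOH, rt) removes the benzyl group to give 3'-hydroxy-5,6,7,8,4'-pentamethoxyflavone F5. AlCl3 in MeCN at rt then cleaves only the carbonyl-chelated 5-O-methyl group to give gardenin D 24.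

**Further compounds**

F1 | step 7 | 2'-hydroxy-3',4',5',6'-tetramethoxyacetophenone | CC(=O)c1c(O)c(OC)c(OC)c(OC)c1OC
F2 | step 7 | (E)-3-(3-benzyloxy-4-methoxyphenyl)-1-(2-hydroxy-3,4,5,6-tetramethoxyphenyl)prop-2-en-1-one | COc1ccc(/C=C/C(=O)c2c(O)c(OC)c(OC)c(OC)c2OC)cc1OCc1ccccc1
F3 | step 2 | 2,3,4,5-tetramethoxyphenyl acetate | CC(=O)Oc1cc(OC)c(OC)c(OC)c1OC
F4 | step 2 | 2-bromo-3,4,5,6-tetramethoxyphenyl acetate | CC(=O)Oc1c(Br)c(OC)c(OC)c(OC)c1OC
F5 | step 9 | 3'-hydroxy-5,6,7,8,4'-pentamethoxyflavone | COc1ccc(-c2cc(=O)c3c(OC)c(OC)c(OC)c(OC)c3o2)cc1O
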